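**Retrosynthetic overview**
1. Target 26 is (4S,5R,9S,10R,13R)-13-hydroxylabd-8(17)-ene-15,19-dioic acid. The endgame removes two temporary carbonyls (C6, C11), cleaves both methyl esters and removes one silyl ether.
2. Key disconnection: ring B is opened across C7–C8 and C9–C10, a formal [4+2] of a ring A 2-silyloxydiene (C10=C5–C6(OSi)=C7) with an allenyl ketone (C17=C8=C9–C11(=O)–C12…C15) that carries the whole side chain.
3. Enabling feature: in ring B the exocyclic methylene carbon C8 lies between C7 and the side-chain carbon C9, so C17=C8=C9 is an allene whose central carbon C8 is electrophilic once C11 is a carbonyl; C10–C5–C6–C7 is a diene on ring A.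
4. Stereocontrol: C4 is set by auxiliary-controlled methylation, C13 is bought with (R)-mevalonolactone, C10 and C9 are relayed from C4 in the key step, and C5 is set by protonation in the next step.
5. Ring order: ring A is bought (the cyclohexanone ring of 1); ring B is closed in the key step.

Key step: step 12

Remark: labdane numbering is used for all atoms (ring A = C1–C5, C10; ring B = C5–C10; C17 = exocyclic CH2 on C8; C18 = 4α-CH3; C19 = 4β-carboxyl; C20 = 10β-CH3; side chain C11–C16).
Assumption: the D-valine tert-butyl ester lithio-enamine of step 2 is taken to give the S quaternary center under the stated additive; the same auxiliary is expected to give either sense depending on the cosolvent, and the variant that gives the S center is the one meant.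

**Step 1**
Reactants: 1 methyl 2-oxocyclohexane-1-carboxylate; 2 D-valine tert-butyl ester
Product: 3 methyl 2-{[(2R)-1-(tert-butoxy)-3-methyl-1-oxobutan-2-yl]amino}cyclohex-1-ene-1-carboxylate
Conditions: BF3·OEt2 (cat.), benzene, reflux, Dean–Stark
Reagents that add atoms: none
Why: Acid-catalysed condensation of a β-keto ester with a primary amine should give the hydrogen-bonded enamino ester; no stereocenter is formed and the valine center is untouched.

**Step 2**
Reactants: 3 enamino ester
Product: 5 methyl (1S)-1-methyl-2-oxocyclohexane-1-carboxylate, via C-methylated imine 4 (not isolated)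
Conditions: LiN(i-Pr)2, toluene, HMPA, −78 °C; MeI; then 10% aq. citric acid, rt
Reagents that add atoms: iodomethane CI; water O
Why: Chiral lithio-enamine alkylation: N-deprotonation gives a chelated aza-enolate whose valine ester shields one face, so iodomethane should set the C4 quaternary center (S), and mild hydrolysis of imine 4 releases the ketone and the auxiliary.

**Step 3**
Reactants: 5 keto ester
Product: 6 methyl (1S)-1,3-dimethyl-2-oxocyclohexane-1-carboxylate (both C3 epimers)
Conditions: LiN(i-Pr)2, THF, −78 °C; MeI, −78 → 0 °C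
Reagents that add atoms: iodomethane CI
Why: Kinetic enolate alkylation: the quaternary C4 leaves only the future C10 enolisable, and the configuration of the new center is irrelevant because it becomes sp2 in step 4.

**Step 4**
Reactants: 6 dimethyl keto ester
Product: 7 methyl (1S)-1,3-dimethyl-2-{[(trifluoromethyl)sulfonyl]oxy}cyclohex-2-ene-1-carboxylate
Conditions: KN(SiMe3)2, THF, −78 °C; PhNTf2, −78 → 0 °C
Reagents that add atoms: N-phenylbis(trifluoromethanesulfonimide) O=S(=O)(N(c1ccccc1)S(=O)(=O)C(F)(F)F)C(F)(F)F
Why: Enol triflate formation from the only possible enolate should fix the tetrasubstituted C5=C10 double bond regiospecifically.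

**Step 5**
Reactants: 7 enol triflate
Product: 9 methyl (1S)-2-acetyl-1,3-dimethylcyclohex-2-ene-1-carboxylate, via ethoxy diene 8 (not isolated)
Conditions: tributyl(1-ethoxyvinyl)stannane, Pd(PPh3)4 (5 mol %), LiCl, THF, reflux; then 1 M HCl, THF, rt
Reagents that add atoms: tributyl(1-ethoxyvinyl)stannane CCCC[Sn](CCCC)(CCCC)C(=C)OCC; water O
Why: Stille coupling of the enol triflate with an acyl-anion-equivalent vinylstannane, then enol ether hydrolysis, should put the C6–C7 acetyl group on C5.

**Step 6**
Reactants: 9 enone
Product: 10 methyl (1S)-2-{1-[(tert-butyldimethylsilyl)oxy]ethenyl}-1,3-dimethylcyclohex-2-ene-1-carboxylate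
Conditions: KN(SiMe3)2, THF, −78 °C; TBSCl, −78 → 0 °C
Reagents that add atoms: tert-butyldimethylsilyl chloride CC(C)(C)[Si](C)(C)Cl
Why: Kinetic deprotonation of the methyl ketone at C7 (cross-conjugated enolate) and O-silylation should give the 2-silyloxydiene; no stereocenter is involved.

**Step 7**
Reactants: 11 (R)-mevalonolactone
Product: 12 (4R)-4-methyl-4-[(triethylsilyl)oxy]oxan-2-one
Conditions: TESOTf, 2,6-lutidine, CH2Cl2, 0 °C
Reagents that add atoms: triethylsilyl trifluoromethanesulfonate CC[Si](CC)(CC)OS(=O)(=O)C(F)(F)F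
Why: Silyl triflate silylation of the tertiary alcohol protects C13–OH (a free hydroxyl would add to the later allenone); the bought C13 center is not touched.

**Step 8**
Reactants: 12 silylated lactone
Product: 14 methyl (3R)-5-hydroxy-3-methyl-3-[(triethylsilyl)oxy]pentanoate, via potassium carboxylate 13 (not isolated)
Conditions: KOH (1.0 equiv), MeOH/H2O, 0 °C; evaporate; MeI, DMF, rt; used at once
Reagents that add atoms: potassium hydroxide [K+].[OH-]; iodomethane CI
Why: Saponification opens the lactone and SN2 O-methylation of the carboxylate should give the δ-hydroxy ester, which is oxidised immediately to avoid relactonisation.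

**Step 9**
Reactants: 14 hydroxy ester
Product: 15 methyl (3R)-3-methyl-5-oxo-3-[(triethylsilyl)oxy]pentanoate
Conditions: Dess–Martin periodinane, NaHCO3, CH2Cl2, 0 °C → rt
Reagents that add atoms: none
Why: Dess–Martin oxidation of the primary alcohol under buffered conditions should give the C11 aldehyde without loss of the β-silyloxy group.

**Step 10**
Reactants: 15 aldehyde
Product: 16 methyl (3R)-5-hydroxy-3-methyl-3-[(triethylsilyl)oxy]oct-7-ynoate (both C5 epimers)
Conditions: propargyl bromide, Zn dust, THF/sat. aq. NH4Cl, 0 °C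
Reagents that add atoms: propargyl bromide C#CCBr
Why: Barbier propargylation: the allenylzinc species adds to the aldehyde by SE2′ chemoselectively beside the ester, and the new carbinol center is erased in step 11.

**Step 11**
Reactants: 16 homopropargylic alcohol
Product: 18 methyl (3R)-3-methyl-5-oxo-3-[(triethylsilyl)oxy]octa-6,7-dienoate, via alkynyl ketone 17 (not isolated)
Conditions: Dess–Martin periodinane, NaHCO3, CH2Cl2, 0 °C; then Et3N (0.2 equiv), 0 °C; used at once
Reagents that add atoms: none
Why: Dess–Martin oxidation gives the β,γ-alkynyl ketone, which should isomerise under mild amine base (propargyl–allenyl prototropy) to the conjugated terminal allenyl ketone.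

**Step 12**
Reactants: 10 ring A silyloxydiene; 18 allenyl ketone
Product: 20 dimethyl (13R)-6-[(tert-butyldimethylsilyl)oxy]-11-oxo-13-[(triethylsilyl)oxy]labda-5,8(17)-diene-15,19-dioate (9α-H; 10β-CH3; 4β-CO2Me), via Michael-stage ion pair 19 (not isolated)
Conditions: Tf2NH (10 mol %), CH2Cl2, −78 → −40 °C; then Et3N
Reagents that add atoms: none
Why: Triflimide is silylated by a trace of 10 to give the silyl triflimide, which activates the C11 ketone of 18; the diene terminus C7 then adds to the central allene carbon C8 (Mukaiyama–Michael) to give ion pair 19, whose silyl dienol ether carbon C9 closes ring B on C10 of the silyloxyallyl cation and passes the silyl cation on, so the net change is a [4+2] cycloaddition across C8=C9 that leaves C8=C17 as the exocyclic methylene. The closest known reaction type is the triflimide- or Lewis-acid-promoted stepwise Diels–Alder reaction of hindered 1-(1-silyloxyvinyl)cyclohexenes with allenyl esters and ketones. Ring B closes in a 6-(enolexo)-endo-trig Michael mode. C10 is controlled by the C4 center of ring A: the ester, which has the smaller axial demand and avoids the C6–O bond, should sit pseudoaxial so that C9 enters anti to it and C20 ends cis to C19; C9 is set by the exo placement of the acyl group away from the C6 silyloxy group, which puts H9 anti to C20. The step needs regioselectivity (nucleophilic diene terminus C7 matched with the electrophilic central allene carbon C8), 1,4- over 1,2-addition (soft silyl enol ether, hindered ketone) and face selectivity at C10 (pseudoaxial C19 ester, and a smaller CO2Me/CH3 than CH3/CH3 syn-axial strain in the product-like transition state).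

**Step 13**
Reactants: 20 cycloadduct
Product: 21 dimethyl (13R)-6,11-dioxo-13-[(triethylsilyl)oxy]labd-8(17)-ene-15,19-dioate (5α-H)
Conditions: Bu4NF, AcOH (1:1), THF, 0 °C
Reagents that add atoms: none
Why: Buffered fluoride should cleave the silyl enol ether selectively (the tertiary triethylsilyl ether is far slower), and protonation at C5 from the α face, opposite the axial C20 methyl and C19 ester, gives the trans ring fusion, which is also the thermodynamic one.

**Step 14**
Reactants: 21 diketone
Product: 22 dimethyl (13R)-6,11-bis[2-(4-methylbenzenesulfonyl)hydrazinylidene]-13-[(triethylsilyl)oxy]labd-8(17)-ene-15,19-dioate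
Conditions: TsNHNH2 (3 equiv), PPTS (5 mol %), THF, 4 Å MS, 45 °C
Reagents that add atoms: 4-methylbenzenesulfonohydrazide Cc1ccc(cc1)S(=O)(=O)NN
Why: Condensation of both ketones with tosylhydrazide under weak acid should give the bis(tosylhydrazone); the weakly acidic, aprotic conditions are chosen to keep the 8(17) double bond out of conjugation and the silyl ether intact.

**Step 15**
Reactants: 22 bis(tosylhydrazone)
Product: 24 dimethyl (13R)-13-[(triethylsilyl)oxy]labd-8(17)-ene-15,19-dioate, via bis(diazene) 23 (not isolated)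
Conditions: catecholborane, CHCl3, 0 °C → rt; then NaOAc·3H2O, reflux
Reagents that add atoms: none
Why: Caglioti-type tosylhydrazone reduction: hydride adds to each C=N, acetate-induced loss of sulfinate gives the diazene, and loss of N2 should leave CH2 at C6 and C11 without touching the isolated alkene or any stereocenter.

**Step 16**
Reactants: 24 diester
Product: 25 (13R)-13-[(triethylsilyl)oxy]labd-8(17)-ene-15,19-dioic acid
Conditions: NaSEt, DMF, 100 °C; then cold 1 M HCl
Reagents that add atoms: none
Why: SN2 dealkylation of both methyl esters at the methyl carbon by thiolate should bypass the hindered axial C19 carbonyl, and the silyl ether guards C13–O against retro-aldol or elimination.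

**Step 17**
Reactants: 25 silyl ether diacid
Product: 26 (4S,5R,9S,10R,13R)-13-hydroxylabd-8(17)-ene-15,19-dioic acid (target)
Conditions: HF·pyridine, THF, 0 °C → rt
Reagents that add atoms: none
Why: Fluoride-mediated desilylation of the tertiary silyl ether under weakly acidic conditions should not isomerise the exocyclic alkene or dehydrate the tertiary alcohol.

**Compound list**
1 | methyl 2-oxocyclohexane-1-carboxylate | COC(=O)C1CCCCC1=O | starting material
2 | D-valine tert-butyl ester | CC(C)[C@@H](N)C(=O)OC(C)(C)C | starting material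
3 | methyl 2-{[(2R)-1-(tert-butoxy)-3-methyl-1-oxobutan-2-yl]amino}cyclohex-1-ene-1-carboxylate | COC(=O)C1=C(N[C@H](C(C)C)C(=O)OC(C)(C)C)CCCC1 | intermediate
4 | methyl (1S)-2-{[(2R)-1-(tert-butoxy)-3-methyl-1-oxobutan-2-yl]imino}-1-methylcyclohexane-1-carboxylate | COC(=O)[C@@]1(C)CCCCC1=N[C@H](C(C)C)C(=O)OC(C)(C)C | intermediate
5 | methyl (1S)-1-methyl-2-oxocyclohexane-1-carboxylate | COC(=O)[C@@]1(C)CCCCC1=O | intermediate
6 | methyl (1S)-1,3-dimethyl-2-oxocyclohexane-1-carboxylate (C3 epimers) | COC(=O)[C@@]1(C)CCCC(C)C1=O | intermediate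
7 | methyl (1S)-1,3-dimethyl-2-{[(trifluoromethyl)sulfonyl]oxy}cyclohex-2-ene-1-carboxylate | COC(=O)[C@@]1(C)CCCC(C)=C1OS(=O)(=O)C(F)(F)F | intermediate
8 | methyl (1S)-2-(1-ethoxyethenyl)-1,3-dimethylcyclohex-2-ene-1-carboxylate | COC(=O)[C@@]1(C)CCCC(C)=C1C(=C)OCC | intermediate
9 | methyl (1S)-2-acetyl-1,3-dimethylcyclohex-2-ene-1-carboxylate | COC(=O)[C@@]1(C)CCCC(C)=C1C(C)=O | intermediate
10 | methyl (1S)-2-{1-[(tert-butyldimethylsilyl)oxy]ethenyl}-1,3-dimethylcyclohex-2-ene-1-carboxylate | COC(=O)[C@@]1(C)CCCC(C)=C1C(=C)O[Si](C)(C)C(C)(C)C | intermediate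
11 | (R)-mevalonolactone, (4R)-4-hydroxy-4-methyloxan-2-one | O=C1C[C@](C)(O)CCO1 | starting material
12 | (4R)-4-methyl-4-[(triethylsilyl)oxy]oxan-2-one | O=C1C[C@](C)(O[Si](CC)(CC)CC)CCO1 | intermediate
13 | potassium (3R)-5-hydroxy-3-methyl-3-[(triethylsilyl)oxy]pentanoate | [K+].[O-]C(=O)C[C@](C)(O[Si](CC)(CC)CC)CCO | intermediate
14 | methyl (3R)-5-hydroxy-3-methyl-3-[(triethylsilyl)oxy]pentanoate | COC(=O)C[C@](C)(O[Si](CC)(CC)CC)CCO | intermediate
15 | methyl (3R)-3-methyl-5-oxo-3-[(triethylsilyl)oxy]pentanoate | COC(=O)C[C@](C)(O[Si](CC)(CC)CC)CC=O | intermediate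
16 | methyl (3R)-5-hydroxy-3-methyl-3-[(triethylsilyl)oxy]oct-7-ynoate (C5 epimers) | COC(=O)C[C@](C)(O[Si](CC)(CC)CC)CC(O)CC#C | intermediate
17 | methyl (3R)-3-methyl-5-oxo-3-[(triethylsilyl)oxy]oct-7-ynoate | COC(=O)C[C@](C)(O[Si](CC)(CC)CC)CC(=O)CC#C | intermediate
18 | methyl (3R)-3-methyl-5-oxo-3-[(triethylsilyl)oxy]octa-6,7-dienoate | COC(=O)C[C@](C)(O[Si](CC)(CC)CC)CC(=O)C=C=C | intermediate
19 | Michael-stage ion pair: O-silyl oxocarbenium (C6) / silyl dienol ether (C11) with triflimide counter-ion | COC(=O)[C@@]1(C)CCCC(C)=C1C(CC(=C)C=C(O[Si](C)(C)C(C)(C)C)C[C@@](C)(O[Si](CC)(CC)CC)CC(=O)OC)=[O+][Si](C)(C)C(C)(C)C.O=S(=O)([N-]S(=O)(=O)C(F)(F)F)C(F)(F)F | intermediate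
20 | dimethyl (13R)-6-[(tert-butyldimethylsilyl)oxy]-11-oxo-13-[(triethylsilyl)oxy]labda-5,8(17)-diene-15,19-dioate | C=C1CC(O[Si](C)(C)C(C)(C)C)=C2[C@](C)(CCC[C@]2(C)C(=O)OC)[C@H]1C(=O)C[C@@](C)(O[Si](CC)(CC)CC)CC(=O)OC | intermediate
21 | dimethyl (13R)-6,11-dioxo-13-[(triethylsilyl)oxy]labd-8(17)-ene-15,19-dioate | C=C1CC(=O)[C@@H]2[C@](C)(CCC[C@]2(C)C(=O)OC)[C@H]1C(=O)C[C@@](C)(O[Si](CC)(CC)CC)CC(=O)OC | intermediate
22 | dimethyl (13R)-6,11-bis[2-(4-methylbenzenesulfonyl)hydrazinylidene]-13-[(triethylsilyl)oxy]labd-8(17)-ene-15,19-dioate | C=C1CC(=NNS(=O)(=O)c3ccc(C)cc3)[C@@H]2[C@](C)(CCC[C@]2(C)C(=O)OC)[C@H]1C(=NNS(=O)(=O)c1ccc(C)cc1)C[C@@](C)(O[Si](CC)(CC)CC)CC(=O)OC | intermediate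
23 | dimethyl (13R)-6,11-bis(diazenyl)-13-[(triethylsilyl)oxy]labd-8(17)-ene-15,19-dioate | C=C1CC(N=N)[C@@H]2[C@](C)(CCC[C@]2(C)C(=O)OC)[C@H]1C(N=N)C[C@@](C)(O[Si](CC)(CC)CC)CC(=O)OC | intermediate
24 | dimethyl (13R)-13-[(triethylsilyl)oxy]labd-8(17)-ene-15,19-dioate | C=C1CC[C@@H]2[C@](C)(CCC[C@]2(C)C(=O)OC)[C@H]1CC[C@@](C)(O[Si](CC)(CC)CC)CC(=O)OC | intermediate
25 | (13R)-13-[(triethylsilyl)oxy]labd-8(17)-ene-15,19-dioic acid | C=C1CC[C@@H]2[C@](C)(CCC[C@]2(C)C(=O)O)[C@H]1CC[C@@](C)(O[Si](CC)(CC)CC)CC(=O)O | intermediate
26 | (4S,5R,9S,10R,13R)-13-hydroxylabd-8(17)-ene-15,19-dioic acid | C=C1CC[C@@H]2[C@](C)(CCC[C@]2(C)C(=O)O)[C@H]1CC[C@@](C)(O)CC(=O)O | target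

**Step count**
Total: 17 steps. Longest linear sequence: 12 steps (steps 1–6, then 12–17); the side-chain branch is 5 steps (7–11).

**Steps most likely to fail**

Step 12. What may go wrong: poor facial selectivity at C10 (the CO2Me/CH3 pair on C4 is a weak control element), the wrong exo/endo sense at C9, or loss of the silyl group from ion pair 19 before ring closure. Fallback: the annulation is run as two discrete operations, the second under thermodynamic control. From 10 and 18, a Mukaiyama–Michael addition with stoichiometric TiCl4 (CH2Cl2, −78 °C, aqueous work-up) should give the open-chain Michael adduct F1. A reversible base-mediated intramolecular Michael addition (Cs2CO3, MeCN, rt) of the C9 dienolate to the enone carbon C10 should then close ring B and favour the isomer with the smaller syn-axial CO2Me/CH3 pair. This returns to the route at diketone 21.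

Step 14. What may go wrong: migration of the 8(17) double bond into conjugation with the C6 or C11 carbonyl, epimerisation at C9 through the ene-hydrazine, or no condensation at the hindered C6 ketone. Fallback: from 21, near-neutral thioketalisation with 1,2-bis(trimethylsilylthio)ethane and ZnI2 (Et2O, 0 °C → rt) should give the bis(1,3-dithiolane) F2. Radical desulfurisation with Bu3SnH and AIBN (toluene, reflux) then returns to the route at 24.

Step 5. What may go wrong: slow transmetalation at the tetrasubstituted enol triflate flanked by a quaternary carbon, with S–O cleavage back to ketone 6 or protodetriflation winning. Fallback: from 6, addition of ethynylmagnesium bromide with CeCl3 (THF, −78 °C) should give the propargylic alcohol F3. A Rupe rearrangement (HCO2H, 80 °C; dehydration can only go toward C10) then returns to the route at enone 9.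

**Further compounds**
F1 | step 12 | methyl (1S)-1,3-dimethyl-2-[(7R)-9-methoxy-7-methyl-3-methylidene-5,9-dioxo-7-(triethylsilyloxy)nonanoyl]cyclohex-2-ene-1-carboxylate | COC(=O)[C@@]1(C)CCCC(C)=C1C(=O)CC(=C)CC(=O)C[C@@](C)(O[Si](CC)(CC)CC)CC(=O)OC
F2 | step 14 | bis(1,3-dithiolane) of 21 at C6 and C11 | C=C1CC2(SCCS2)[C@@H]3[C@](C)(CCC[C@]3(C)C(=O)OC)[C@H]1C4(SCCS4)C[C@@](C)(O[Si](CC)(CC)CC)CC(=O)OC
F3 | step 5 | methyl (1S)-2-ethynyl-2-hydroxy-1,3-dimethylcyclohexane-1-carboxylate | COC(=O)[C@@]1(C)CCCC(C)C1(O)C#C
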